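**Retrosynthetic overview**

1. Numbering used throughout (daucane): C1 quaternary ring-fusion carbon (CH3), C2 CH(OH), C3 CH2, C4 C(OH)(i-Pr), C5 ring-fusion CH, C6 CH(O-angeloyl), C7 CH2, C8 C(CH3)=, C9 =CH, C10 CH(O-angeloyl).
2. 32 ⇐ C2-ketone bis-angelate 31 (hydride anti to the angular methyl) ⇐ keto triol 29 ⇐ ring-closing metathesis at C8=C9 (seven-membered ring, formed last) of cyclopentanone 28 ⇐ N–O cleavage of isoxazoline 26.
3. Key disconnection: the C2–C1 bond of the cyclopentane together with O–C10. The enabling feature is the 1,3-dioxygenated array C2(OH)–C1(quaternary)–C10(O) that straddles the five- and seven-membered rings, with C2 and the C10 oxygen cis on C1. This is a masked isoxazoline, so an intramolecular nitrile oxide cycloaddition of the acyclic (Z)-dienyl oxime 21 closes the cyclopentane and the isoxazoline at once.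
4. 21 ⇐ (Z)-dienol 18 ⇐ δ-lactone 15 (temporary ring that fixes the (Z)-C1=C10 geometry; opened by i-Bu2AlH reduction and Wittig methylenation) ⇐ Evans syn aldol adduct 11 of imide 8 with aldehyde 9 (C6 from ethyl (3R)-4-chloro-3-hydroxybutanoate, C5 from the auxiliary). The isopropyl group is added to a C4 ketone after the cycloaddition.
5. Order of ring formation: temporary dihydropyranone → cyclopentane plus isoxazoline (key step) → cycloheptene.

Key step: step 14

Remarks: TBS = tert-butyldimethylsilyl, Bn = benzyl. The C4 carbinol configuration made in step 6 is inconsequential because C4 is oxidised in step 15. Lactol 16 (anomers) and oxime 21 (E/Z) are carried as mixtures.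

**Route**

Step 1
Reactants: 1 ethyl (3R)-4-chloro-3-hydroxybutanoate
Product: 2 ethyl 2-[(2R)-oxiran-2-yl]acetate
Conditions: Ag2O, MeCN, 50 °C, dark
Reagents that add atoms: none
Why: silver-assisted intramolecular Williamson etherification of the chlorohydrin should close the epoxide under non-basic conditions (no isomerisation to the 4-hydroxycrotonate), the C–O bond at the stereocentre (future C6) staying intact.

Step 2
Reactants: 2 ethyl 2-[(2R)-oxiran-2-yl]acetate
Product: 3 ethyl (3S)-3-hydroxy-5-methylhex-5-enoate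
Conditions: isopropenylmagnesium bromide, CuI (10 mol %), THF, −40 °C
Reagents that add atoms: isopropenylmagnesium bromide C=C(C)[Mg]Br
Why: copper-catalysed Grignard opening of a terminal epoxide at its CH2 carbon, faster than ester addition at −40 °C, should attach the C7–C8 methallyl unit without touching the stereocentre (the descriptor changes from R to S only through the priority rules).

Step 3
Reactants: 3 ethyl (3S)-3-hydroxy-5-methylhex-5-enoate
Product: 4 ethyl (3S)-3-(TBS-oxy)-5-methylhex-5-enoate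
Conditions: TBSCl, imidazole, DMF, rt
Reagents that add atoms: tert-butyldimethylsilyl chloride CC(C)(C)[Si](C)(C)Cl
Why: standard silylation of a secondary alcohol; the C6 oxygen stays masked until step 17.

Step 4
Reactants: 4 ethyl (3S)-3-(TBS-oxy)-5-methylhex-5-enoate
Product: 5 (3S)-3-(TBS-oxy)-5-methylhex-5-enoic acid
Conditions: LiOH, THF/MeOH/H2O, 0 °C → rt; then aq HCl to pH 4
Reagents that add atoms: lithium hydroxide [Li+].[OH-]
Why: saponification of the ethyl ester with cold LiOH, which β-silyloxy esters tolerate without β-elimination.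

Step 5
Reactants: 5 (3S)-3-(TBS-oxy)-5-methylhex-5-enoic acid; 6 (4S)-4-benzyl-1,3-oxazolidin-2-one
Product: 8 (4S)-4-benzyl-3-[(3S)-3-(TBS-oxy)-5-methylhex-5-enoyl]-1,3-oxazolidin-2-one, via mixed pivalic anhydride 7 (not isolated)
Conditions: t-BuCOCl, Et3N, THF, −20 °C; then 6, LiCl, rt
Reagents that add atoms: none
Why: N-acylation of the oxazolidinone by the mixed anhydride under LiCl/Et3N activation is the standard route to Evans imides and does not affect C6.

Step 6
Reactants: 8 (4S)-4-benzyl-3-[(3S)-3-(TBS-oxy)-5-methylhex-5-enoyl]-1,3-oxazolidin-2-one; 9 3-(TBS-oxy)propanal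
Product: 11 (4S)-4-benzyl-3-[(2R,3R)-2-[(1S)-1-(TBS-oxy)-3-methylbut-3-en-1-yl]-5-(TBS-oxy)-3-hydroxypentanoyl]-1,3-oxazolidin-2-one, via boron enolate 10 (not isolated)
Conditions: Bu2BOTf, i-Pr2NEt, CH2Cl2, −78 → 0 °C; then 9, −78 → 0 °C; pH 7 buffer, MeOH, H2O2
Reagents that add atoms: none
Why: Evans syn aldol reaction through the (Z)-boron enolate and a closed chair transition state, in which the (S)-benzyl auxiliary shields one enolate face and so sets C5 (configuration of 32) independently of the C6 silyl ether, the new C4 carbinol (syn) being a placeholder that is oxidised in step 15.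

Step 7
Reactants: 11 the syn aldol imide
Product: 12 (2R,3R)-2-[(1S)-1-(TBS-oxy)-3-methylbut-3-en-1-yl]-5-(TBS-oxy)-3-hydroxy-N-methoxy-N-methylpentanamide
Conditions: MeNHOMe·HCl, AlMe3, CH2Cl2, −20 → 0 °C
Reagents that add atoms: N,O-dimethylhydroxylamine hydrochloride CNOC.Cl
Why: aluminium amide transamidation of the aldol imide to the Weinreb amide, assisted by the free β-hydroxyl, should release auxiliary 6 without epimerising C5.

Step 8
Reactants: 12 the Weinreb amide
Product: 13 (3R,4R)-3-[(1S)-1-(TBS-oxy)-3-methylbut-3-en-1-yl]-6-(TBS-oxy)-4-hydroxyhexan-2-one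
Conditions: MeMgBr (3 equiv), THF, 0 °C
Reagents that add atoms: methylmagnesium bromide C[Mg]Br
Why: Weinreb ketone synthesis, the chelated tetrahedral intermediate preventing over-addition, should give the methyl ketone that supplies C1 and its methyl group.

Step 9
Reactants: 13 the β-hydroxy methyl ketone
Product: 15 (5R,6R)-5-[(1S)-1-(TBS-oxy)-3-methylbut-3-en-1-yl]-6-[2-(TBS-oxy)ethyl]-4-methyl-5,6-dihydro-2H-pyran-2-one, via phosphorane ester 14 (not isolated)
Conditions: Ph3P=C=C=O, toluene, 110 °C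
Reagents that add atoms: (triphenylphosphoranylidene)ketene O=C=C=P(c1ccccc1)(c1ccccc1)c1ccccc1
Why: addition of the C4 hydroxyl to the ketenylidene phosphorane gives ester ylide 14, whose intramolecular Wittig reaction with the methyl ketone should close the α,β-unsaturated δ-lactone, so that the new C1=C10 double bond is necessarily cis inside the six-membered ring (C5 and C9 on the same side).

Step 10
Reactants: 15 the unsaturated δ-lactone
Product: 16 (5R,6R)-5-[(1S)-1-(TBS-oxy)-3-methylbut-3-en-1-yl]-6-[2-(TBS-oxy)ethyl]-4-methyl-5,6-dihydro-2H-pyran-2-ol (anomers)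
Conditions: i-Bu2AlH (1.2 equiv), CH2Cl2, −78 °C
Reagents that add atoms: none
Why: 1,2-reduction of the unsaturated lactone by i-Bu2AlH stops at the lactol at −78 °C.

Step 11
Reactants: 16 the lactol
Product: 18 (3R,4R,5Z)-1-(TBS-oxy)-4-[(1S)-1-(TBS-oxy)-3-methylbut-3-en-1-yl]-5-methylocta-5,7-dien-3-ol, via open-chain hydroxy enal 17 (not isolated)
Conditions: Ph3PCH3Br, KN(SiMe3)2, THF, 0 °C → rt
Reagents that add atoms: methyltriphenylphosphonium bromide C[P+](c1ccccc1)(c1ccccc1)c1ccccc1.[Br-]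
Why: Wittig methylenation of the lactol through its open (Z)-hydroxy enal form 17 should give the (Z)-1,3-diene with the ring-derived geometry retained, and it frees the C4 hydroxyl.

Step 12
Reactants: 18 the (Z)-dienol bis-silyl ether
Product: 19 (3R,4R,5Z)-4-[(1S)-1-(TBS-oxy)-3-methylbut-3-en-1-yl]-5-methylocta-5,7-diene-1,3-diol
Conditions: HF·pyridine, pyridine, THF, 0 °C
Reagents that add atoms: none
Why: under buffered HF·pyridine the primary silyl ether is cleaved much faster than the hindered secondary one at C6 (steric differentiation).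

Step 13
Reactants: 19 the 1,3-diol
Product: 21 oxime of (3R,4R,5Z)-4-[(1S)-1-(TBS-oxy)-3-methylbut-3-en-1-yl]-3-hydroxy-5-methylocta-5,7-dienal, via aldehyde 20 (not isolated)
Conditions: TEMPO (10 mol %), PhI(OAc)2, CH2Cl2, rt; then NH2OH·HCl, pyridine, EtOH, rt
Reagents that add atoms: hydroxylamine hydrochloride NO.Cl
Why: the oxoammonium oxidation is selective for the primary alcohol over the secondary C4 carbinol, and the β-hydroxy aldehyde is condensed at once to the aldoxime, whose E/Z mixture is of no consequence.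

Step 14
Reactants: 21 the (Z)-dienyl aldoxime
Product: 23 (3R,3aR,4R,5R)-3-ethenyl-4-[(1S)-1-(TBS-oxy)-3-methylbut-3-en-1-yl]-3a-methyl-3a,4,5,6-tetrahydro-3H-cyclopenta[c][1,2]oxazol-5-ol, via nitrile oxide 22 (not isolated)
Conditions: aq NaOCl, CH2Cl2 (5 mM, slow addition of 21), 0 °C → rt
Reagents that add atoms: none
Why: NaOCl converts oxime 21 into nitrile oxide 22, which should undergo a concerted, suprafacial intramolecular [3+2] cycloaddition across the C1=C10 bond of the diene; the closest known reaction type is the fused-mode intramolecular nitrile oxide–olefin cycloaddition of 5-hexenyl nitrile oxides onto trisubstituted alkenes and dienes, which gives cyclopenta-fused isoxazolines with a quaternary ring-fusion carbon. The cyclopentane closes in 5-exo mode through the C2–C1 bond and the isoxazoline closes through O–C10, the three-atom tether (C3–C4–C5) making attack of the dipole carbon on the proximal alkene carbon C1 the only strain-free mode. The quaternary centre C1 and the carbinol centre C10 are set relative to each other stereospecifically by the (Z)-geometry of the alkene (C5 and C9 cis), so that C2 and the C10 oxygen end up cis on C1 as in 32. Their configuration relative to C5 is controlled by 1,3-allylic strain: the C5 hydrogen eclipses the alkene on the side of the cis vinyl group, the tether then reaches one face of C1 and the silyloxyalkyl arm (C6) lies on the other, which places the C10 and C6 arms trans on the new ring. The step needs site selectivity (C1=C10 over the terminal vinyl and the methallyl alkene, secured by ring size, five against seven or more), this facial selectivity, and suppression of furoxan formation, secured by slow generation of 22 at high dilution. The free C4 hydroxyl and the silyl ether are inert.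

Step 15
Reactants: 23 the bicyclic isoxazoline alcohol
Product: 24 (3R,3aR,4S)-3-ethenyl-4-[(1S)-1-(TBS-oxy)-3-methylbut-3-en-1-yl]-3a-methyl-3,3a,4,6-tetrahydro-5H-cyclopenta[c][1,2]oxazol-5-one
Conditions: Dess–Martin periodinane, CH2Cl2, 0 °C → rt
Reagents that add atoms: none
Why: Dess–Martin oxidation of the only free hydroxyl to the cyclopentanone under neutral conditions that should not epimerise C5 or affect the isoxazoline and the silyl ether.

Step 16
Reactants: 24 the C4 ketone
Product: 25 (3R,3aR,4S,5R)-3-ethenyl-4-[(1S)-1-(TBS-oxy)-3-methylbut-3-en-1-yl]-3a-methyl-5-(propan-2-yl)-3a,4,5,6-tetrahydro-3H-cyclopenta[c][1,2]oxazol-5-ol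
Conditions: i-PrMgCl, CeCl3, THF, −78 → −20 °C
Reagents that add atoms: isopropylmagnesium chloride CC(C)[Mg]Cl
Why: the weakly basic organocerium reagent adds to enolisable, hindered ketones (here C3 is activated by both C=O and C=N) where Grignard reagents enolise or reduce, and should attack C4 from the face opposite the pseudo-axial C1 methyl and the C5 side chain, giving the tertiary carbinol with isopropyl cis to H-5 as in 32.

Step 17
Reactants: 25 the tertiary alcohol silyl ether
Product: 26 (3R,3aR,4S,5R)-3-ethenyl-4-[(1S)-1-hydroxy-3-methylbut-3-en-1-yl]-3a-methyl-5-(propan-2-yl)-3a,4,5,6-tetrahydro-3H-cyclopenta[c][1,2]oxazol-5-ol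
Conditions: Bu4NF, THF, rt
Reagents that add atoms: none
Why: fluoride cleavage of the secondary silyl ether frees the C6 hydroxyl, the isoxazoline and the tertiary alcohol being inert.

Step 18
Reactants: 26 the isoxazoline diol
Product: 28 (2S,3S,4R)-4-hydroxy-3-[(1S)-1-hydroxy-3-methylbut-3-en-1-yl]-2-[(1R)-1-hydroxyprop-2-en-1-yl]-2-methyl-4-(propan-2-yl)cyclopentan-1-one, via hydroxy imine 27 (not isolated)
Conditions: Mo(CO)6, MeCN/H2O (15:1), 80 °C
Reagents that add atoms: water O
Why: reductive N–O cleavage of the isoxazoline by zerovalent molybdenum gives β-hydroxy imine 27, hydrolysed in situ to the β-hydroxy ketone, without reduction of the alkenes and, because C1 is quaternary, without dehydration across C1–C10 or epimerisation.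

Step 19
Reactants: 28 the cyclopentanone triol
Product: 29 (3R,3aS,4S,8R,8aS)-3,4,8-trihydroxy-6,8a-dimethyl-3-(propan-2-yl)-3,3a,4,5,8,8a-hexahydroazulen-1(2H)-one
Conditions: second-generation Grubbs catalyst (5 mol %), CH2Cl2 (2 mM), 40 °C
Reagents that add atoms: none
Why: ring-closing metathesis of the C10 vinyl group with the 1,1-disubstituted methallyl alkene should form the trisubstituted C8=C9 bond in the seven-membered ring, the trans arrangement of the two arms on the cyclopentane giving the trans ring fusion directly.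

Step 20
Reactants: 29 the bicyclic keto triol; 30 angelic acid
Product: 31 (3R,3aS,4S,8R,8aS)-3-hydroxy-6,8a-dimethyl-1-oxo-3-(propan-2-yl)-1,2,3,3a,4,5,8,8a-octahydroazulene-4,8-diyl bis[(2Z)-2-methylbut-2-enoate]
Conditions: 30 (6 equiv), 2,4,6-trichlorobenzoyl chloride, Et3N, toluene, rt; then 29, 80 °C
Reagents that add atoms: none
Why: Yamaguchi-type esterification through the preformed mixed anhydride acylates the two secondary hydroxyls (C6 and C10) without Z to E isomerisation of the angeloyl group, while the tertiary C4 hydroxyl does not react and C2 is still masked as the ketone.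

Step 21
Reactants: 31 the bis-angelate ketone
Product: 32 (1R,3R,3aS,4S,8R,8aR)-1,3-dihydroxy-6,8a-dimethyl-3-(propan-2-yl)-1,2,3,3a,4,5,8,8a-octahydroazulene-4,8-diyl bis[(2Z)-2-methylbut-2-enoate]
Conditions: NaBH4, CeCl3·7H2O, MeOH, −78 → −40 °C
Reagents that add atoms: none
Why: Luche-type borohydride reduction in which hydride should approach the cyclopentanone anti to the pseudo-axial angular methyl on the adjacent quaternary carbon (the usual course for cyclopentanones next to a methyl-bearing trans ring-fusion carbon), giving the C2 hydroxyl cis to that methyl, the conjugated esters being untouched at this temperature.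

**Compound list**

1 | ethyl (3R)-4-chloro-3-hydroxybutanoate | CCOC(=O)C[C@@H](O)CCl | starting material
2 | ethyl 2-[(2R)-oxiran-2-yl]acetate | CCOC(=O)C[C@@H]1CO1 | intermediate
3 | ethyl (3S)-3-hydroxy-5-methylhex-5-enoate | CCOC(=O)C[C@@H](O)CC(C)=C | intermediate
4 | ethyl (3S)-3-(TBS-oxy)-5-methylhex-5-enoate | CCOC(=O)C[C@@H](O[Si](C)(C)C(C)(C)C)CC(C)=C | intermediate
5 | (3S)-3-(TBS-oxy)-5-methylhex-5-enoic acid | OC(=O)C[C@@H](O[Si](C)(C)C(C)(C)C)CC(C)=C | intermediate
6 | (4S)-4-benzyl-1,3-oxazolidin-2-one | O=C1OC[C@H](Cc2ccccc2)N1 | starting material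
7 | (3S)-3-(TBS-oxy)-5-methylhex-5-enoic pivalic anhydride (not isolated) | CC(C)(C)C(=O)OC(=O)C[C@@H](O[Si](C)(C)C(C)(C)C)CC(C)=C | intermediate
8 | (4S)-4-benzyl-3-[(3S)-3-(TBS-oxy)-5-methylhex-5-enoyl]-1,3-oxazolidin-2-one | O=C1OC[C@H](Cc2ccccc2)N1C(=O)C[C@@H](O[Si](C)(C)C(C)(C)C)CC(C)=C | intermediate
9 | 3-(TBS-oxy)propanal | O=CCCO[Si](C)(C)C(C)(C)C | starting material
10 | (Z)-dibutylboron enolate of imide 8 (not isolated) | CCCCB(CCCC)O/C(=C\[C@@H](O[Si](C)(C)C(C)(C)C)CC(C)=C)N1C(=O)OC[C@@H]1Cc1ccccc1 | intermediate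
11 | (4S)-4-benzyl-3-[(2R,3R)-2-[(1S)-1-(TBS-oxy)-3-methylbut-3-en-1-yl]-5-(TBS-oxy)-3-hydroxypentanoyl]-1,3-oxazolidin-2-one | O=C1OC[C@H](Cc2ccccc2)N1C(=O)[C@@H]([C@@H](O[Si](C)(C)C(C)(C)C)CC(C)=C)[C@H](O)CCO[Si](C)(C)C(C)(C)C | intermediate
12 | (2R,3R)-2-[(1S)-1-(TBS-oxy)-3-methylbut-3-en-1-yl]-5-(TBS-oxy)-3-hydroxy-N-methoxy-N-methylpentanamide | CON(C)C(=O)[C@@H]([C@@H](O[Si](C)(C)C(C)(C)C)CC(C)=C)[C@H](O)CCO[Si](C)(C)C(C)(C)C | intermediate
13 | (3R,4R)-3-[(1S)-1-(TBS-oxy)-3-methylbut-3-en-1-yl]-6-(TBS-oxy)-4-hydroxyhexan-2-one | CC(=O)[C@@H]([C@@H](O[Si](C)(C)C(C)(C)C)CC(C)=C)[C@H](O)CCO[Si](C)(C)C(C)(C)C | intermediate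
14 | (triphenylphosphoranylidene)acetate of 13 at the C4 hydroxyl (not isolated) | CC(=O)[C@@H]([C@@H](O[Si](C)(C)C(C)(C)C)CC(C)=C)[C@H](OC(=O)C=P(c1ccccc1)(c1ccccc1)c1ccccc1)CCO[Si](C)(C)C(C)(C)C | intermediate
15 | (5R,6R)-5-[(1S)-1-(TBS-oxy)-3-methylbut-3-en-1-yl]-6-[2-(TBS-oxy)ethyl]-4-methyl-5,6-dihydro-2H-pyran-2-one | CC1=CC(=O)O[C@H](CCO[Si](C)(C)C(C)(C)C)[C@@H]1[C@@H](O[Si](C)(C)C(C)(C)C)CC(C)=C | intermediate
16 | (5R,6R)-5-[(1S)-1-(TBS-oxy)-3-methylbut-3-en-1-yl]-6-[2-(TBS-oxy)ethyl]-4-methyl-5,6-dihydro-2H-pyran-2-ol (anomers) | CC1=CC(O)O[C@H](CCO[Si](C)(C)C(C)(C)C)[C@@H]1[C@@H](O[Si](C)(C)C(C)(C)C)CC(C)=C | intermediate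
17 | (2Z,4R,5R)-4-[(1S)-1-(TBS-oxy)-3-methylbut-3-en-1-yl]-7-(TBS-oxy)-5-hydroxy-3-methylhept-2-enal (not isolated) | O=C/C=C(/C)[C@@H]([C@@H](O[Si](C)(C)C(C)(C)C)CC(C)=C)[C@H](O)CCO[Si](C)(C)C(C)(C)C | intermediate
18 | (3R,4R,5Z)-1-(TBS-oxy)-4-[(1S)-1-(TBS-oxy)-3-methylbut-3-en-1-yl]-5-methylocta-5,7-dien-3-ol | C=C/C=C(/C)[C@@H]([C@@H](O[Si](C)(C)C(C)(C)C)CC(C)=C)[C@H](O)CCO[Si](C)(C)C(C)(C)C | intermediate
19 | (3R,4R,5Z)-4-[(1S)-1-(TBS-oxy)-3-methylbut-3-en-1-yl]-5-methylocta-5,7-diene-1,3-diol | C=C/C=C(/C)[C@@H]([C@@H](O[Si](C)(C)C(C)(C)C)CC(C)=C)[C@H](O)CCO | intermediate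
20 | (3R,4R,5Z)-4-[(1S)-1-(TBS-oxy)-3-methylbut-3-en-1-yl]-3-hydroxy-5-methylocta-5,7-dienal (not isolated) | C=C/C=C(/C)[C@@H]([C@@H](O[Si](C)(C)C(C)(C)C)CC(C)=C)[C@H](O)CC=O | intermediate
21 | oxime of aldehyde 20 (E/Z mixture) | C=C/C=C(/C)[C@@H]([C@@H](O[Si](C)(C)C(C)(C)C)CC(C)=C)[C@H](O)CC=NO | intermediate
22 | (3R,4R,5Z)-4-[(1S)-1-(TBS-oxy)-3-methylbut-3-en-1-yl]-3-hydroxy-5-methylocta-5,7-dienenitrile oxide (not isolated) | C=C/C=C(/C)[C@@H]([C@@H](O[Si](C)(C)C(C)(C)C)CC(C)=C)[C@H](O)CC#[N+][O-] | intermediate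
23 | (3R,3aR,4R,5R)-3-ethenyl-4-[(1S)-1-(TBS-oxy)-3-methylbut-3-en-1-yl]-3a-methyl-3a,4,5,6-tetrahydro-3H-cyclopenta[c][1,2]oxazol-5-ol | C=C[C@H]1ON=C2C[C@@H](O)[C@H]([C@@H](O[Si](C)(C)C(C)(C)C)CC(C)=C)[C@@]12C | intermediate
24 | (3R,3aR,4S)-3-ethenyl-4-[(1S)-1-(TBS-oxy)-3-methylbut-3-en-1-yl]-3a-methyl-3,3a,4,6-tetrahydro-5H-cyclopenta[c][1,2]oxazol-5-one | C=C[C@H]1ON=C2CC(=O)[C@H]([C@@H](O[Si](C)(C)C(C)(C)C)CC(C)=C)[C@@]12C | intermediate
25 | (3R,3aR,4S,5R)-3-ethenyl-4-[(1S)-1-(TBS-oxy)-3-methylbut-3-en-1-yl]-3a-methyl-5-(propan-2-yl)-3a,4,5,6-tetrahydro-3H-cyclopenta[c][1,2]oxazol-5-ol | C=C[C@H]1ON=C2C[C@@](O)(C(C)C)[C@H]([C@@H](O[Si](C)(C)C(C)(C)C)CC(C)=C)[C@@]12C | intermediate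
26 | (3R,3aR,4S,5R)-3-ethenyl-4-[(1S)-1-hydroxy-3-methylbut-3-en-1-yl]-3a-methyl-5-(propan-2-yl)-3a,4,5,6-tetrahydro-3H-cyclopenta[c][1,2]oxazol-5-ol | C=C[C@H]1ON=C2C[C@@](O)(C(C)C)[C@H]([C@@H](O)CC(C)=C)[C@@]12C | intermediate
27 | ketimine corresponding to ketone 28 (not isolated) | C=C[C@@H](O)[C@@]1(C)C(=N)C[C@@](O)(C(C)C)[C@@H]1[C@@H](O)CC(C)=C | intermediate
28 | (2S,3S,4R)-4-hydroxy-3-[(1S)-1-hydroxy-3-methylbut-3-en-1-yl]-2-[(1R)-1-hydroxyprop-2-en-1-yl]-2-methyl-4-(propan-2-yl)cyclopentan-1-one | C=C[C@@H](O)[C@@]1(C)C(=O)C[C@@](O)(C(C)C)[C@@H]1[C@@H](O)CC(C)=C | intermediate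
29 | (3R,3aS,4S,8R,8aS)-3,4,8-trihydroxy-6,8a-dimethyl-3-(propan-2-yl)-3,3a,4,5,8,8a-hexahydroazulen-1(2H)-one | O[C@H]1CC(C)=C[C@@H](O)[C@@]2(C)C(=O)C[C@@](O)(C(C)C)[C@H]12 | intermediate
30 | angelic acid, (2Z)-2-methylbut-2-enoic acid | C/C=C(/C)C(=O)O | starting material
31 | (3R,3aS,4S,8R,8aS)-3-hydroxy-6,8a-dimethyl-1-oxo-3-(propan-2-yl)-1,2,3,3a,4,5,8,8a-octahydroazulene-4,8-diyl bis[(2Z)-2-methylbut-2-enoate] | C/C=C(/C)C(=O)O[C@H]1CC(C)=C[C@@H](OC(=O)/C(C)=C\C)[C@@]2(C)C(=O)C[C@@](O)(C(C)C)[C@H]12 | intermediate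
32 | (1R,3R,3aS,4S,8R,8aR)-1,3-dihydroxy-6,8a-dimethyl-3-(propan-2-yl)-1,2,3,3a,4,5,8,8a-octahydroazulene-4,8-diyl bis[(2Z)-2-methylbut-2-enoate] (CNP0249167.2) | C/C=C(/C)C(=O)O[C@H]1CC(C)=C[C@@H](OC(=O)/C(C)=C\C)[C@@]2(C)[C@H](O)C[C@@](O)(C(C)C)[C@H]12 | target

**Step count and risks**

Total steps: 21. Longest linear sequence: 21 steps (1 → 32); 6, 9 and 30 are purchased.

The three steps most likely to fail:

Step 14. What may go wrong is erosion of facial selectivity (reaction through conformers that do not keep the C5 hydrogen eclipsed with the alkene) or dimerisation of the nitrile oxide to a furoxan before it cyclises. The fallback changes the dipole to a silyl nitronate, which cannot dimerise and is bulkier. It sets out from diol 19: iodination of the primary hydroxyl (I2, PPh3, imidazole, CH2Cl2) would give the iodide F1, and NaNO2 with phloroglucinol in DMSO the nitroalkane F2. Me3SiCl and Et3N in benzene would then form the silyl nitronate F3 (the C4 hydroxyl is silylated as well), which should cyclise by intramolecular silyl nitronate–olefin cycloaddition to the N-silyloxyisoxazolidine F4. Treatment with TsOH in CH2Cl2/MeOH eliminates trimethylsilanol and frees the C4 hydroxyl, and the route is rejoined at 23.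

Step 20. What may go wrong is incomplete acylation of the neopentyl C10 hydroxyl, Z to E isomerisation of the acyl group, or base-induced retro-aldol cleavage or β-elimination of the β-hydroxy ketone on prolonged heating with amine. The fallback builds the (Z)-esters on the molecule instead of transferring them. It sets out from 29: carbodiimide coupling (DCC, catalytic DMAP, CH2Cl2, rt) with 2-[bis(2,2,2-trifluoroethoxy)phosphoryl]propanoic acid would give the bis-phosphonate F5. Still–Gennari olefination of both phosphonates with acetaldehyde (KN(SiMe3)2, 18-crown-6, THF, −78 °C) should then give the (Z)-2-methylbut-2-enoates, and the route is rejoined at 31.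

Step 21. What may go wrong is hydride delivery from the methyl-bearing face (poor facial selectivity at the last stereocentre). The fallback reverses the order and uses internal delivery. It sets out from 29: Me4NBH(OAc)3 in MeCN/AcOH at −30 °C should reduce the C2 ketone by hydride transfer from boron bound to the C10 oxygen, that is from the face anti to the angular methyl, giving the tetraol F6. Esterification with two equivalents of the mixed anhydride of step 20 would then acylate the C6 and C10 hydroxyls, the C2 hydroxyl (neopentyl, cis to the angular methyl and hydrogen-bonded to the C4 hydroxyl) being expected to react last, and the route is rejoined at 32.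

Further compounds
F1 | step 14 | (3R,4R,5Z)-4-[(1S)-1-(TBS-oxy)-3-methylbut-3-en-1-yl]-1-iodo-5-methylocta-5,7-dien-3-ol | C=C/C=C(/C)[C@@H]([C@@H](O[Si](C)(C)C(C)(C)C)CC(C)=C)[C@H](O)CCI
F2 | step 14 | (3R,4R,5Z)-4-[(1S)-1-(TBS-oxy)-3-methylbut-3-en-1-yl]-5-methyl-1-nitroocta-5,7-dien-3-ol | C=C/C=C(/C)[C@@H]([C@@H](O[Si](C)(C)C(C)(C)C)CC(C)=C)[C@H](O)CC[N+](=O)[O-]
F3 | step 14 | trimethylsilyl nitronate of F2, C4 hydroxyl as trimethylsilyl ether | C=C/C=C(/C)[C@@H]([C@@H](O[Si](C)(C)C(C)(C)C)CC(C)=C)[C@H](O[Si](C)(C)C)CC=[N+]([O-])O[Si](C)(C)C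
F4 | step 14 | N-(trimethylsilyloxy)isoxazolidine corresponding to 23, C4 hydroxyl as trimethylsilyl ether | C=C[C@H]1ON(O[Si](C)(C)C)[C@H]2C[C@@H](O[Si](C)(C)C)[C@H]([C@@H](O[Si](C)(C)C(C)(C)C)CC(C)=C)[C@@]12C
F5 | step 20 | C6,C10-bis{2-[bis(2,2,2-trifluoroethoxy)phosphoryl]propanoate} of 29 (epimers at the phosphonate carbons) | CC(C(=O)O[C@H]1CC(C)=C[C@@H](OC(=O)C(C)P(=O)(OCC(F)(F)F)OCC(F)(F)F)[C@@]2(C)C(=O)C[C@@](O)(C(C)C)[C@H]12)P(=O)(OCC(F)(F)F)OCC(F)(F)F
F6 | step 21 | (1R,3R,3aS,4S,8R,8aR)-6,8a-dimethyl-3-(propan-2-yl)-1,2,3,3a,4,5,8,8a-octahydroazulene-1,3,4,8-tetrol | O[C@H]1CC(C)=C[C@@H](O)[C@@]2(C)[C@H](O)C[C@@](O)(C(C)C)[C@H]12
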